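Follow time along Sunday's readings: this flask has been followed to 15.0 h and is asked about at 30 h.

| flask | free monomer | pre-initiator | impurity | remark | time |
|---|---|---|---|---|---|
| Sunday's | 0.20 M | 4.2 mM | 2.5 mM | the very flask that is asked about, followed so far |  |
| flask | 0.20 M | 4.2 mM | 2.5 mM |  | 30 h |

Sunday's run (percent of the free monomer charged)

| time / h | monomer in chains / % | free monomer / % |
|---|---|---|
| 4.00 | 42.7 | 55.4 |
| 8.00 | 52.8 | 47.9 |
| 12.0 | 53.7 | 44.8 |
| 15.0 | 54.3 | 47.2 |

(standard deviation of a reading: 1 percentage point)

- whether the average number of monomer units in a chain (chains begun, living or dead) reaches 100 by 30 h (yes / no)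
- average number of monomer units in a chain (chains begun, living or dead) at 30 h

- the average divides the monomer in chains by the number of chains begun, living and dead together
- the analysis behind the earlier runs scatters by 1 percentage point, standard deviation
- the earlier runs do not show the number of chains; that part of a forecast is a guess

Read the chain column downward. Monomer in chains stands at 42.7% after 4.00 h and 52.8% after 8.00 h, then reaches 54.3% after 15.0 h, a late rise of 1.5 percentage points against a scatter of 1 point per reading. Treat that as a plateau. Now read across: the two columns add to 98.1% in the first row and 102% in the last, so Sunday's readings show no monomer going missing. Average the last 3 rows to get the plateau reading U, 53.6%, and carry it to 30 h. In this flask that is 0.107 M of monomer in chains.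

The table gives no denominator, so guess one. Define the chain count N as pre-initiator charged less impurity charged, 1.70 mM, supposing that each impurity destroys one initiator before a chain starts. My reckoning for this flask is then 63.1 units per chain. Reaching 100 in this flask needs 1.07 mM of chains, and N is larger, so I answer no.

The forecast answers no and gives 50, reading that “Growth has stopped with monomer still available”; my figure stands higher.

The flask gives no and 64.1 at 30 h.

    free monomer + initiator → living end + monomer in chains (k = 0.0260 M⁻¹ s⁻¹)
    free monomer + living end → monomer in chains + living end, rate k2*[living end]*[free monomer] (k = 0.0780 M⁻¹ s⁻¹)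
    monomer in chains + living end → free monomer + living end, rate k3*[living end] as long as [monomer in chains] is above zero (k = 0.00710 s⁻¹)
    initiator + impurity → spent initiator (k = 100 M⁻¹ s⁻¹)
    pre-initiator ⇌ initiator (K = 0.890, k = 9.00 × 10⁻⁴ s⁻¹)

At 30 h this flask holds 0.00170 M of living ends, matching N, and 0.00250 M of spent initiator. With charges as given, the pseudo-first-order time constant of initiator against impurity is 4.00 s, and against free monomer 192 s, longer by a factor of 48.0. Now take a neighbour flask with 0.017 M of pre-initiator: N becomes 14.5 mM, and U predicts 7.39. That neighbour flask gives 7.52.

(The numbers in the tables are simulated with constants of no real substance; scatter was added.)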